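Atom labels follow the target SMILES order: ring A is C2 (CMe2), C4 (CHBr), C6, C7, C8 (C(CH3)O), C19 (CH); ring B adds O10, C11=C12HBr, the oxirane C14/C17 and C18.
The gem-dimethyl carbon C2 lying between the secondary bromide C4 and C19 in ring A is the retron of a bromonium-triggered 1,2-methyl shift, so C4–Br and one C2–CH3 bond are cut back to a 1,2-dimethylcyclohexenol.
Other cuts, in retrosynthetic order: O10–C11 together with C12–Br (anti bromoetherification of an alkyne), the oxirane C–O bonds, C11–C14 (Sonogashira), C14=C17 (Wittig), C8–O and C19–H (hydroboration), C18–C19 (Stille), C8–CH3 (enolate methylation).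
Forward: ring A is bought as 2-methylcyclohexenone and kept throughout; the side chain is joined at C19 and grown to a (Z)-enyne; the oxirane is made on the open chain; ring B closes last by 7-exo-dig attack of the C8 hydroxyl.
Stereochemistry: C4 by chirality transfer from the carbinol of a catalytic asymmetric methyl addition; C8/C19 by syn hydroboration; C14/C17 by reagent-controlled Shi epoxidation of the (Z)-alkene; the E enol ether by anti addition.
Key step: step 2

Assumption: the facial senses of the two reagent-controlled steps (1 and 10) are taken from the accepted transition-state models; if either proves opposite, the antipodal ligand or ketone is used.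

Step 1
Reactants: 1 2-methylcyclohex-2-en-1-one; 2 dimethylzinc
Product: 3 (1R)-1,2-dimethylcyclohex-2-en-1-ol
Conditions: ZnMe2 (3 equiv), Ti(OiPr)4 (1.2 equiv), bis(2-exo-hydroxybornane-10-sulfonamide) of (1R,2R)-cyclohexane-1,2-diamine (10 mol %), toluene/hexane, rt; aq. NH4Cl
Reagents that add atoms: dimethylzinc C[Zn]C
Why: Titanium-promoted, ligand-accelerated 1,2-addition of a dialkylzinc to a cyclic α-substituted enone is a known catalytic asymmetric ketone alkylation in which the C2 methyl differentiates the two sides of the carbonyl, and the chiral titanium bis(sulfonamide) diolate delivers methyl to the Si face to set the (R)-carbinol, the stereocentre that step 2 relays to C4.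

Step 2
Reactants: 3 (1R)-1,2-dimethylcyclohex-2-en-1-ol; 4 N-bromosuccinimide
Product: 5 (3S)-3-bromo-2,2-dimethylcyclohexan-1-one
Conditions: NBS (1.05 equiv), NaHCO3, 4 Å MS, CH2Cl2, −40 → 0 °C, dark
Reagents that add atoms: N-bromosuccinimide O=C1CCC(=O)N1Br
Why: NBS transfers Br+ to C4 of the trisubstituted alkene on the face of the hydroxyl (hydrogen bond to the succinimide carbonyl, and anti to the pseudoaxial carbinol methyl that A(1,2) strain with the C2 methyl enforces), positive charge builds up on the tertiary carbon C2, and the pseudoaxial methyl on C19, antiperiplanar to the forming C–Br bond, shifts to C2 while the oxygen lone pair closes to the C19 ketone. The closest known reaction type is the halonium-induced semipinacol rearrangement of tertiary allylic alcohols to β-halo ketones with an α-quaternary carbon, here with methyl rather than aryl or ring-bond migration. No ring is closed, and the six-membered ring is kept because the ring C19–C8 bond lies near the alkene plane and cannot overlap with the C2 orbital, so ring contraction is stereoelectronically disfavoured. The only new stereocentre, C4, is controlled by the carbinol centre: bromine must enter anti to the migrating methyl, so the (R)-carbinol is traded for the (S)-bromide with transfer of chirality. The step needs Markovnikov polarisation (bromine on the secondary carbon, secured by the C2 methyl), methyl migration ahead of bromohydrin or bromo-epoxide formation (anhydrous non-nucleophilic medium; in the reactive conformer the hydroxyl is syn to the bromonium and cannot close an oxirane) and no radical allylic bromination (dark, low temperature).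

Step 3
Reactants: 5 (3S)-3-bromo-2,2-dimethylcyclohexan-1-one; 6 iodomethane
Product: 8 (3S)-3-bromo-2,2,6-trimethylcyclohexan-1-one (both C6 epimers), via lithium enolate 7 (not isolated)
Conditions: LiN(iPr)2 (1.1 equiv), THF, −78 °C; MeI, −78 → −20 °C
Reagents that add atoms: iodomethane CI
Why: Kinetic enolisation with the lithium amide can take place only towards C8 because the other α-carbon is quaternary (which also rules out E1cB loss of the β-bromide), and SN2 C-methylation of the enolate installs the C8 methyl, the new centre being left unassigned since it is planarised again in step 4.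

Step 4
Reactants: 8 (3S)-3-bromo-2,2,6-trimethylcyclohexan-1-one; 9 N-phenylbis(trifluoromethanesulfonimide)
Product: 11 (5S)-5-bromo-2,6,6-trimethylcyclohex-1-en-1-yl trifluoromethanesulfonate, via potassium enolate 10 (not isolated)
Conditions: KN(SiMe3)2 (1.2 equiv), THF, −78 °C; PhNTf2, −78 → 0 °C
Reagents that add atoms: N-phenylbis(trifluoromethanesulfonimide) O=S(=O)(N(c1ccccc1)S(=O)(=O)C(F)(F)F)C(F)(F)F
Why: The single remaining α-hydrogen gives the tetrasubstituted potassium enolate regiospecifically and O-sulfonylation with PhNTf2, the standard enol triflate synthesis used for 2,2,6-trimethylcyclohexanones, activates C19 for cross-coupling while leaving the neopentyl secondary bromide untouched at low temperature.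

Step 5
Reactants: 11 (5S)-5-bromo-2,6,6-trimethylcyclohex-1-en-1-yl trifluoromethanesulfonate; 12 tributyl(ethenyl)stannane
Product: 13 (4S)-4-bromo-2-ethenyl-1,3,3-trimethylcyclohex-1-ene
Conditions: Pd2(dba)3 (2.5 mol %), AsPh3 (20 mol %), LiCl (3 equiv), N-methylpyrrolidone, 45 °C
Reagents that add atoms: tributyl(ethenyl)stannane C=C[Sn](CCCC)(CCCC)CCCC
Why: Stille coupling of hindered 2,6,6-trimethylcyclohexenyl triflates with alkenylstannanes under Pd2(dba)3/AsPh3/LiCl conditions is well precedented, zerovalent palladium inserting into the C(sp2)–OTf bond far faster than into the unactivated secondary C–Br bond, and it forms the C18–C19 bond without creating a stereocentre.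

Step 6
Reactants: 13 (4S)-4-bromo-2-ethenyl-1,3,3-trimethylcyclohex-1-ene; 14 hydrogen peroxide
Product: 16 (1S,2S,4S)-4-bromo-2-(2-hydroxyethyl)-1,3,3-trimethylcyclohexan-1-ol, via cyclic borane 15 (not isolated)
Conditions: BH3·THF (2.5 equiv), THF, 0 → 40 °C; then NaOH, H2O2, H2O, 0 °C → rt
Reagents that add atoms: hydrogen peroxide OO
Why: Hydroboration–oxidation: borane first adds to the vinyl group with boron on the terminal carbon C17 and the tethered B–H then adds syn across the tetrasubstituted alkene (cyclic hydroboration of a diene), boron to C8 and hydrogen to C19 on the same face, so that oxidation with retention fixes the cis C8–O/C19–H relationship, while the face is chosen by the half-chair with equatorial bromine, in which the pseudoaxial C2 methyl shields the β-face and boron ends equatorial on the α-face, a conformational bias that is backed up by crystallisation of diol 16.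

Step 7
Reactants: 16 (1S,2S,4S)-4-bromo-2-(2-hydroxyethyl)-1,3,3-trimethylcyclohexan-1-ol
Product: 17 (3aS,5S,7aS)-5-bromo-4,4,7a-trimethyloctahydro-1-benzofuran-2-ol (both anomers)
Conditions: Dess–Martin periodinane (1.2 equiv), NaHCO3, CH2Cl2, 0 °C
Reagents that add atoms: none
Why: Dess–Martin oxidation converts only the primary alcohol (the tertiary one cannot be oxidised) into the aldehyde, which is captured by the C8 hydroxyl as the five-membered lactol, so that the C17 carbonyl is unveiled in protected form and no ring stereocentre is touched.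

Step 8
Reactants: 17 (3aS,5S,7aS)-5-bromo-4,4,7a-trimethyloctahydro-1-benzofuran-2-ol; 18 ethyltriphenylphosphonium iodide; 19 iodine
Product: 21 (1S,2S,4S)-4-bromo-2-[(2Z)-3-iodobut-2-en-1-yl]-1,3,3-trimethylcyclohexan-1-ol, via open-chain hydroxy aldehyde 20 (not isolated)
Conditions: EtPPh3I, n-BuLi, THF, rt; I2, −78 °C; NaN(SiMe3)2, −20 °C; then 17 (pre-treated with 1 equiv NaN(SiMe3)2), −78 °C → rt
Reagents that add atoms: ethyltriphenylphosphonium iodide CC[P+](c1ccccc1)(c1ccccc1)c1ccccc1.[I-]; iodine [I][I]
Why: Stork–Zhao-type Wittig olefination with the α-iodo ylide Ph3P=C(I)CH3, which reacts through the open hydroxy aldehyde form of the lactol as is usual for lactol Wittig reactions, forms the C14=C17 bond under kinetic control with iodine cis to the C18 chain, giving the (Z)-trisubstituted vinyl iodide that later dictates the cis oxirane.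

Step 9
Reactants: 21 (1S,2S,4S)-4-bromo-2-[(2Z)-3-iodobut-2-en-1-yl]-1,3,3-trimethylcyclohexan-1-ol; 22 ethynyltrimethylsilane
Product: 24 (1S,2S,4S)-4-bromo-1,3,3-trimethyl-2-[(2Z)-3-methylpent-2-en-4-yn-1-yl]cyclohexan-1-ol, via silylated enyne 23 (not isolated)
Conditions: PdCl2(PPh3)2 (3 mol %), CuI (6 mol %), Et3N, THF, rt; then K2CO3, MeOH, rt
Reagents that add atoms: ethynyltrimethylsilane C#C[Si](C)(C)C
Why: Sonogashira coupling proceeds with retention of alkene geometry at the vinyl iodide, which undergoes oxidative addition to zerovalent palladium far faster than the alkyl bromide, and methanolysis of the alkynylsilane then frees the terminal alkyne of the (Z)-enyne without affecting the tertiary alcohol.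

Step 10
Reactants: 24 (1S,2S,4S)-4-bromo-1,3,3-trimethyl-2-[(2Z)-3-methylpent-2-en-4-yn-1-yl]cyclohexan-1-ol; 25 potassium peroxymonosulfate
Product: 26 (1S,2S,4S)-4-bromo-2-{[(2R,3S)-3-ethynyl-3-methyloxiran-2-yl]methyl}-1,3,3-trimethylcyclohexan-1-ol
Conditions: D-fructose-derived Shi ketone (1,2:4,5-di-O-isopropylidene-β-D-erythro-2,3-hexodiulo-2,6-pyranose, 30 mol %), KHSO5, K2CO3, Bu4NHSO4, MeCN/(MeO)2CH2/aq. Na2B4O7 buffer (pH about 10.5), 0 °C; isolation on Et3N-deactivated silica
Reagents that add atoms: potassium peroxymonosulfate [K+].OOS(=O)(=O)[O-]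
Why: Shi epoxidation: the electrophilic chiral dioxirane epoxidises the trisubstituted alkene of a conjugated enyne chemoselectively (the alkyne, the alcohol and the bromide are inert) and, through the spiro transition state, under reagent control sets both oxirane centres C14 and C17 with oxygen on the face that gives the (2R,3S)-oxirane, the cis relationship of C18 and the alkyne being inherited from the (Z)-alkene.

Step 11
Reactants: 26 (1S,2S,4S)-4-bromo-2-{[(2R,3S)-3-ethynyl-3-methyloxiran-2-yl]methyl}-1,3,3-trimethylcyclohexan-1-ol; 4 N-bromosuccinimide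
Product: 27 (2E,3R,4R,5aS,7S,9aS)-7-bromo-2-(bromomethylidene)-3,4-epoxy-3,6,6,9a-tetramethyldecahydro-1-benzoxepine (CNP0375295.1)
Conditions: NBS (1.05 equiv), NaHCO3, 4 Å MS, MeCN, −20 °C → rt, dark
Reagents that add atoms: N-bromosuccinimide O=C1CCC(=O)N1Br
Why: Electrophilic bromoetherification of an alkynol (halocyclisation): Br+ from NBS adds to the terminal carbon C12 while the C8 hydroxyl, held close by the diequatorial ring A substituents and the cis-oxirane, attacks the internal carbon C11 from the opposite side in a 7-exo-dig closure of ring B, so that anti addition places O10 and bromine trans and gives the (E)-bromomethylidene enol ether, the bicarbonate-buffered medium keeping the oxirane closed.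

Compound list
1 | 2-methylcyclohex-2-en-1-one | CC1=CCCCC1=O | starting material
2 | dimethylzinc | C[Zn]C | starting material
3 | (1R)-1,2-dimethylcyclohex-2-en-1-ol | C[C@@]1(O)CCCC=C1C | intermediate
4 | N-bromosuccinimide | O=C1CCC(=O)N1Br | starting material
5 | (3S)-3-bromo-2,2-dimethylcyclohexan-1-one | CC1(C)[C@@H](Br)CCCC1=O | intermediate
6 | iodomethane | CI | starting material
7 | lithium (5S)-5-bromo-6,6-dimethylcyclohex-1-en-1-olate | CC1(C)[C@@H](Br)CCC=C1O[Li] | intermediate
8 | (3S)-3-bromo-2,2,6-trimethylcyclohexan-1-one, C6 epimer mixture | CC1(C)[C@@H](Br)CCC(C)C1=O | intermediate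
9 | N-phenylbis(trifluoromethanesulfonimide) | O=S(=O)(N(c1ccccc1)S(=O)(=O)C(F)(F)F)C(F)(F)F | starting material
10 | potassium (5S)-5-bromo-2,6,6-trimethylcyclohex-1-en-1-olate | CC1(C)[C@@H](Br)CCC(C)=C1O[K] | intermediate
11 | (5S)-5-bromo-2,6,6-trimethylcyclohex-1-en-1-yl trifluoromethanesulfonate | CC1(C)[C@@H](Br)CCC(C)=C1OS(=O)(=O)C(F)(F)F | intermediate
12 | tributyl(ethenyl)stannane | C=C[Sn](CCCC)(CCCC)CCCC | starting material
13 | (4S)-4-bromo-2-ethenyl-1,3,3-trimethylcyclohex-1-ene | CC1(C)[C@@H](Br)CCC(C)=C1C=C | intermediate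
14 | hydrogen peroxide | OO | starting material
15 | trans-fused cyclic borane, 5-bromo-4,4,7a-trimethyloctahydro-1H-1-benzoborole (B–H; boron bonded to C17 and to the α-face of C8) | CC1(C)[C@@H](Br)CC[C@]2(C)[BH]CC[C@@H]12 | intermediate
16 | (1S,2S,4S)-4-bromo-2-(2-hydroxyethyl)-1,3,3-trimethylcyclohexan-1-ol | CC1(C)[C@@H](Br)CC[C@](C)(O)[C@H]1CCO | intermediate
17 | (3aS,5S,7aS)-5-bromo-4,4,7a-trimethyloctahydro-1-benzofuran-2-ol, both anomers | CC1(C)[C@@H](Br)CC[C@]2(C)OC(O)C[C@@H]12 | intermediate
18 | ethyltriphenylphosphonium iodide | CC[P+](c1ccccc1)(c1ccccc1)c1ccccc1.[I-] | starting material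
19 | iodine | [I][I] | starting material
20 | 2-[(1S,2S,5S)-5-bromo-2-hydroxy-2,6,6-trimethylcyclohexyl]acetaldehyde | CC1(C)[C@@H](Br)CC[C@](C)(O)[C@H]1CC=O | intermediate
21 | (1S,2S,4S)-4-bromo-2-[(2Z)-3-iodobut-2-en-1-yl]-1,3,3-trimethylcyclohexan-1-ol | CC1(C)[C@@H](Br)CC[C@](C)(O)[C@H]1C/C=C(\I)C | intermediate
22 | ethynyltrimethylsilane | C#C[Si](C)(C)C | starting material
23 | (1S,2S,4S)-4-bromo-1,3,3-trimethyl-2-[(2Z)-3-methyl-5-(trimethylsilyl)pent-2-en-4-yn-1-yl]cyclohexan-1-ol | CC1(C)[C@@H](Br)CC[C@](C)(O)[C@H]1C/C=C(\C#C[Si](C)(C)C)C | intermediate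
24 | (1S,2S,4S)-4-bromo-1,3,3-trimethyl-2-[(2Z)-3-methylpent-2-en-4-yn-1-yl]cyclohexan-1-ol | CC1(C)[C@@H](Br)CC[C@](C)(O)[C@H]1C/C=C(\C#C)C | intermediate
25 | potassium peroxymonosulfate | [K+].OOS(=O)(=O)[O-] | starting material
26 | (1S,2S,4S)-4-bromo-2-{[(2R,3S)-3-ethynyl-3-methyloxiran-2-yl]methyl}-1,3,3-trimethylcyclohexan-1-ol | CC1(C)[C@@H](Br)CC[C@](C)(O)[C@H]1C[C@H]2O[C@@]2(C)C#C | intermediate
27 | (2E,3R,4R,5aS,7S,9aS)-7-bromo-2-(bromomethylidene)-3,4-epoxy-3,6,6,9a-tetramethyldecahydro-1-benzoxepine | CC1(C)[C@@H](Br)CC[C@]2(C)O/C(=C/Br)[C@]3(C)O[C@@H]3C[C@@H]12 | target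

Total steps: 11. Longest linear sequence: 11 steps (1 → 27).

Steps most likely to fail

1. Step 11. The hindered C8 hydroxyl may add too slowly to the electron-poor alkyne, so that Br+ is spent on the alkyne C–H or on the product enol ether. Trace acid may also let the same hydroxyl open the oxirane in a 5-exo mode. Fallback: ring B is closed through an acyl–oxygen bond, setting out from vinyl iodide 21 and returning at 27.
   - Carbonylation of 21 (PdCl2(PPh3)2, CO 1 atm, Et3N, DMF, 70 °C) with capture of the acylpalladium by the tertiary hydroxyl should give (5aS,7S,9aS)-7-bromo-3,6,6,9a-tetramethyl-5a,6,7,8,9,9a-hexahydro-1-benzoxepin-2(5H)-one F1.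
   - Nucleophilic epoxidation (tBuOOH, DBU, CH2Cl2) on the face away from the axial C8 methyl should give the epoxy lactone (3R,4R,5aS,7S,9aS)-7-bromo-3,4-epoxy-3,6,6,9a-tetramethyloctahydro-1-benzoxepin-2(3H)-one F2.
   - Methylenation of the lactone carbonyl with Cp2TiMe2 (toluene, 70 °C) should give the exocyclic enol ether (3R,4R,5aS,7S,9aS)-7-bromo-3,4-epoxy-3,6,6,9a-tetramethyl-2-methylidenedecahydro-1-benzoxepine F3.
   - Bromination of F3 with NBS and iPr2NEt (CH2Cl2, −78 °C) then leads to 27.
   - In this variant the alkene geometry is no longer fixed by anti addition; deprotonation of the oxocarbenium ion probably favours the Z isomer, so the geometric isomers would have to be separated or equilibrated photochemically.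

2. Step 6. Facial selectivity may be poor. Bromine next to the gem-dimethyl carbon has only a small equatorial preference, and the ring-flipped half-chair exposes the opposite face. Addition to the hindered tetrasubstituted alkene may also be slow. Fallback: C8 and C19 are set one after the other, setting out from enol triflate 11 and returning at lactol 17.
   - Negishi coupling of 11 with the Reformatsky reagent BrZnCH2CO2tBu (Pd(PPh3)4, THF, 60 °C) should give tert-butyl 2-[(5S)-5-bromo-2,6,6-trimethylcyclohex-1-en-1-yl]acetate F4.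
   - Peracid epoxidation (mCPBA, NaHCO3, CH2Cl2, 0 °C), expected to occur on the face remote from the C–Br dipole, should give tert-butyl 2-[(1R,3S,6S)-3-bromo-2,2,6-trimethyl-7-oxabicyclo[4.1.0]heptan-1-yl]acetate F5.
   - DBU opens the β,γ-epoxy ester by β-elimination to tert-butyl 2-[(2S,5S)-5-bromo-2-hydroxy-2,6,6-trimethylcyclohexylidene]acetate F6 (alkene geometry not defined).
   - Hydroxyl-directed hydrogenation with [Ir(cod)(PCy3)(py)]PF6 (H2, CH2Cl2) delivers hydrogen to C19 on the hydroxyl face and should give tert-butyl 2-[(1S,2S,5S)-5-bromo-2-hydroxy-2,6,6-trimethylcyclohexyl]acetate F7.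
   - CF3CO2H closes the trans-fused lactone (3aS,5S,7aS)-5-bromo-4,4,7a-trimethylhexahydro-1-benzofuran-2(3H)-one F8.
   - iBu2AlH (CH2Cl2, −78 °C) reduces F8 to 17.

3. Step 2. The bromonium ion may be diverted into a bromo-epoxide or bromohydrin, or bromine may enter on the face anti to the hydroxyl, which would erode the enantiomeric purity. Fallback: the free hydroxyl is removed and the oxygen push strengthened, setting out from 3 and returning at 5.
   - Silylation of 3 (Me3SiOTf, 2,6-lutidine, CH2Cl2, −78 °C) should give trimethyl{[(1R)-1,2-dimethylcyclohex-2-en-1-yl]oxy}silane F9.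
   - Treatment of F9 with NBS (CH2Cl2, −40 °C) should trigger the same methyl shift, with loss of the silyl group from the oxocarbenium ion, to give 5.
   - Only the conformer with the pseudoaxial methyl can rearrange, and no oxirane can close.

Further compounds
F1 | step 11 | (5aS,7S,9aS)-7-bromo-3,6,6,9a-tetramethyl-5a,6,7,8,9,9a-hexahydro-1-benzoxepin-2(5H)-one | CC1(C)[C@@H](Br)CC[C@]2(C)OC(=O)C(C)=CC[C@@H]12
F2 | step 11 | (3R,4R,5aS,7S,9aS)-7-bromo-3,4-epoxy-3,6,6,9a-tetramethyloctahydro-1-benzoxepin-2(3H)-one | CC1(C)[C@@H](Br)CC[C@]2(C)OC(=O)[C@]3(C)O[C@@H]3C[C@@H]12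
F3 | step 11 | (3R,4R,5aS,7S,9aS)-7-bromo-3,4-epoxy-3,6,6,9a-tetramethyl-2-methylidenedecahydro-1-benzoxepine | CC1(C)[C@@H](Br)CC[C@]2(C)OC(=C)[C@]3(C)O[C@@H]3C[C@@H]12
F4 | step 6 | tert-butyl 2-[(5S)-5-bromo-2,6,6-trimethylcyclohex-1-en-1-yl]acetate | CC1(C)[C@@H](Br)CCC(C)=C1CC(=O)OC(C)(C)C
F5 | step 6 | tert-butyl 2-[(1R,3S,6S)-3-bromo-2,2,6-trimethyl-7-oxabicyclo[4.1.0]heptan-1-yl]acetate | CC1(C)[C@@H](Br)CC[C@]2(C)O[C@]12CC(=O)OC(C)(C)C
F6 | step 6 | tert-butyl 2-[(2S,5S)-5-bromo-2-hydroxy-2,6,6-trimethylcyclohexylidene]acetate | CC1(C)[C@@H](Br)CC[C@](C)(O)C1=CC(=O)OC(C)(C)C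
F7 | step 6 | tert-butyl 2-[(1S,2S,5S)-5-bromo-2-hydroxy-2,6,6-trimethylcyclohexyl]acetate | CC1(C)[C@@H](Br)CC[C@](C)(O)[C@H]1CC(=O)OC(C)(C)C
F8 | step 6 | (3aS,5S,7aS)-5-bromo-4,4,7a-trimethylhexahydro-1-benzofuran-2(3H)-one | CC1(C)[C@@H](Br)CC[C@]2(C)OC(=O)C[C@@H]12
F9 | step 2 | trimethyl{[(1R)-1,2-dimethylcyclohex-2-en-1-yl]oxy}silane | C[C@@]1(O[Si](C)(C)C)CCCC=C1C
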